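Each substrate molecule that reacts ends as left-handed product P or right-handed product Q, so in percent of the charge, P + Q stays at or below 100. Left-handed substrate is 50% of the charge, so any P above that has crossed from right-handed substrate through the achiral form.

all flasks: gas 5.4 mM (held)
- Thursday's: left-handed substrate 0.024 M; right-handed substrate 0.024 M; temperature −40 °C; run made earlier
- Saturday's: left-handed substrate 0.054 M; right-handed substrate 0.054 M; temperature −8 °C; run made earlier
- winter: left-handed substrate 0.036 M; right-handed substrate 0.036 M; temperature −5 °C; time 40 min
- autumn: left-handed substrate 0.036 M; right-handed substrate 0.036 M; temperature 20 °C; time 40 min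
- dusk: left-handed substrate 0.036 M; right-handed substrate 0.036 M; temperature 10 °C; time 40 min
- dawn: left-handed substrate 0.036 M; right-handed substrate 0.036 M; temperature −35 °C; time 40 min
- noon: left-handed substrate 0.036 M; right-handed substrate 0.036 M; temperature 0 °C; time 40 min
- spring: left-handed substrate 0.036 M; right-handed substrate 0.036 M; temperature −20 °C; time 40 min

| run | time / min | left-handed product / % |
|---|---|---|
| Thursday's | 4.00 | 12.0 |
| Thursday's | 10.0 | 26.7 |
| Thursday's | 15.0 | 34.8 |
| Thursday's | 25.0 | 43.0 |
| Thursday's | 40.0 | 49.2 |
| Thursday's | 50.0 | 50.9 |
| Thursday's | 60.0 | 51.7 |
| Saturday's | 0.667 | 4.1 |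
| Saturday's | 2.00 | 12.0 |
| Saturday's | 3.00 | 17.2 |
| Saturday's | 6.00 | 35.1 |
| Saturday's | 8.00 | 45.8 |
| Saturday's | 12.0 | 60.6 |
| Saturday's | 15.0 | 67.1 |

(standard deviation of a reading: 0.5 percentage points)

- the flasks by amount of left-handed product, in percent of the left-handed substrate and right-handed substrate together charged, highest first, at 40 min (winter / autumn / dusk / dawn / noon / spring)
- the amount of left-handed product, in percent of the left-handed substrate and right-handed substrate together charged of the flask you put first, at 40 min
- the amount of left-handed product, in percent of the left-handed substrate and right-handed substrate together charged of the flask you put last, at 40 min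

- partner is single-handed; left-handed substrate and right-handed substrate are mirror images of each other, charged as a racemate, each of them at the stated concentration
- at the start none of partner is dissolved
- the analysis behind the earlier runs scatters by 0.5 percentage points, standard deviation
- steps thought possible: partner + left-handed substrate -> left-handed product; partner + right-handed substrate -> right-handed product; left-handed substrate <-> achiral form; right-handed substrate <-> achiral form; 2 partner -> self-condensation product; gas <-> partner; partner <-> dormant form
- the handed part of partner does not stay in what it makes, so the products of the two hands are mirror images too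

The readings show P, not Q. But the sum bounds the unseen product, so we treat Q as the correction:

Q ≤ 100 − P

ρ = P / (100 − P)

Saturday's last reading, at −8 °C: ρ = 2.04

Thursday's last reading, at −40 °C: ρ = 1.07

This ρ, the floor under the product ratio P/Q, becomes the ratio itself once both substrates and the achiral form are gone, because then Q = 100 − P. Saturday's floor, as read, is higher than Thursday's. Saturday's run was also still climbing, with 6.5 percentage points gained in its last 3.00 min.

Our own reckoning stops at a bound. We expect winter, near Saturday's temperature and given 40 min, to stand above 67.1%, and dawn, near Thursday's temperature, to stand near 51.7%.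

The forecast is noon > dusk > winter > autumn > spring > dawn, with 93% at the top and 52% at the bottom. Of the warm flasks it says: “The order among the warm flasks is therefore a judgement call, with a shallow optimum near 0 °C.” Its top value means a floor of 13.3, which is more than Saturday's floor.

The flasks give autumn > dusk > noon > winter > spring > dawn, with 79.3% at the top and 52.0% at the bottom.

    partner + left-handed substrate → left-handed product (k = 2.10 /M/s, Ea = 45.0 kJ/mol)
    partner + right-handed substrate → right-handed product (k = 0.900 /M/s, Ea = 37.0 kJ/mol)
    left-handed substrate ⇌ achiral form (K = 0.0290, k = 0.00350 /s, Ea = 73.0 kJ/mol, ΔH = −35.0 kJ/mol)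
    right-handed substrate ⇌ achiral form (K = 0.0290, k = 0.00350 /s, Ea = 73.0 kJ/mol, ΔH = −35.0 kJ/mol)
    2 partner → self-condensation product (k = 0.220 /M/s, Ea = 43.0 kJ/mol)
    gas ⇌ partner, rate k6*(csat - [partner]) (kL = 0.0390 /s)
    partner ⇌ dormant form (K = 39.0, k = 0.0530 /s, Ea = 57.0 kJ/mol, ΔH = −10.0 kJ/mol)
    (constants at −20 °C)

In autumn at 40.0 min, left-handed substrate, right-handed substrate and achiral form stand at 0%, 0% and 0%, and right-handed product at 20.7%. The floor is therefore the ratio itself, 3.84, which is more than Saturday's 2.04 and less than the 13.3 of the forecast. Dawn still holds 2.84% of right-handed substrate at 40.0 min. Its floor is 1.08, and its product ratio, with right-handed product at 44.3%, is higher, at 1.17.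

The readings are calculated with made-up constants; scatter was added.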